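**Plan**

- Route numbering for all bicyclic compounds: C1 carbinol carbon (O, isopropyl), C2, C3, C4 quaternary (CH3), C5, C6, C7 (CH3), C8, C9 (CHOH), C10 ring-fusion CH. Ring A = C1–C2–C3–C4–C10, ring B = C4–C5–C6–C7–C8–C9–C10. β is the face of the C4 methyl, α the other.
- Retrosynthesis: the vanillate acyl–O bond at C1, the epoxide oxygen, the C9–H and C10–H bonds and the C1–isopropyl bond are cut first. Ring B is then, at the enol level, a cyclohepta-1,4-diene (C6=C7 and enol ether C9=C10, sp3 C8 between them, C4–C5 opposite) fused to the cyclopentenone ring A. That is the product pattern of a cis-divinylcyclopropane Cope shift, so C4–C5 and then C7–C8/C7–C9 (carbenoid carbon C7) are cut last.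
- Forward: ring A is bought (3-methylcyclopentenone) and given a 1-ethoxyvinyl arm; ring B closes in step 4; then isopropyl on C1, ester to C7 methyl, adjustment of the oxygen pattern, vanillate.
- Stereochemistry: C4 from the chiral dirhodium catalyst, relayed through the cyclopropane. A temporary 9β carbinol (CBS) directs oxygen to the β face of C1. C10 by enolate protonation, C9 by hydride delivery from the C1 hydroxyl, the epoxide by the C9 hydroxyl.

Key step: step 4

Remark on the chemistry: the sense of induction of Rh2(DOSP)4 known for monosubstituted alkenes (alkene substituent cis to the donor group) is assumed to hold for the 1,1-disubstituted enol ether of 4, with the cyclopentenyl group in the place of that substituent; on this basis the S catalyst is specified.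

**Step 1**
Reactants: 1 3-methylcyclopent-2-en-1-one
Product: 2 2-iodo-3-methylcyclopent-2-en-1-one
Conditions: I2, pyridine, CH2Cl2, 0 °C → rt
Reagents that add atoms: iodine, II
Why: Pyridine adds reversibly to the enone β-carbon, the enolate is iodinated and pyridine is expelled (addition–elimination α-iodination of an enone), which should give the 2-iodo enone.

**Step 2**
Reactants: 2 2-iodo-3-methylcyclopent-2-en-1-one; 3 tributyl(1-ethoxyethenyl)stannane
Product: 4 2-(1-ethoxyethenyl)-3-methylcyclopent-2-en-1-one
Conditions: Pd(PPh3)4 (5 mol %), CuI (10 mol %), DMF, 60 °C; aq. KF work-up; Et3N-deactivated silica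
Reagents that add atoms: none
Why: Stille coupling of the alkenyl iodide (zerovalent palladium, copper co-catalysis) transfers the intact enol ether, so the enol double bond is placed by the reagent and not by an enolisation; the ethyl ether is used because its stannane is commercial and the derived vinylogous ethyl ester serves step 7.

**Step 3**
Reactants: 5 methyl but-3-enoate
Product: 6 methyl 2-diazobut-3-enoate
Conditions: 4-acetamidobenzenesulfonyl azide, DBU, MeCN, 0 °C; used at once, cold
Reagents that add atoms: 4-acetamidobenzenesulfonyl azide, CC(=O)Nc1ccc(cc1)S(=O)(=O)N=[N+]=[N-]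
Why: Regitz diazo transfer to the doubly activated C2 of the β,γ-unsaturated ester gives the vinyldiazoacetate, which is not stored because it cyclises to a pyrazole.

**Step 4**
Reactants: 4 2-(1-ethoxyethenyl)-3-methylcyclopent-2-en-1-one; 6 methyl 2-diazobut-3-enoate
Product: 8 (4R)-bicyclic vinylogous ester (C1 ketone; C9-ethoxy C9=C10 enol ether; C6=C7 carrying CO2Me on C7), via cis-divinylcyclopropane 7 (not isolated)
Conditions: Rh2(S-DOSP)4 (1 mol %), hexanes, −40 °C → rt, slow addition of 6 (2 equiv); then PhMe, 90 °C
Reagents that add atoms: none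
Why: The catalyst turns 6 into a donor/acceptor rhodium vinylcarbenoid whose carbon C7 adds to the electron-rich ethoxyethene unit C8=C9 of 4 in a concerted, asynchronous cyclopropanation (C7–C8 ahead of C7–C9, charge on C9 held by the ethoxy group). The closest known reaction type is the tandem cyclopropanation/Cope rearrangement of vinyldiazoacetates with 1,3-dienes, a formal (4+3) cycloaddition also known for 2-oxygenated dienes. Ring B is closed not end to end but by the [3,3] shift of cis-divinylcyclopropane 7 through a boat transition state, which breaks C7–C9 and makes C4–C5 (ring expansion to the cyclohepta-1,4-diene). The one stereocentre that remains, C4, is set by the catalyst: it fixes the configuration of 7, and in the boat only the rotamer with C4 over the three-membered ring can react, so one face of C4 bonds to C5. The step needs chemoselection for the enol ether alkene over the tetrasubstituted, electron-poor enone alkene (secured by the electrophilic carbenoid; the hydrocarbon solvent disfavours the zwitterionic (3+2) path), cis placement of the ethenyl and cyclopentenyl groups (the usual preference of the alkene substituent for the side of the donor group), and enantioselection. Because the C4 methyl points inward in the boat, the Cope step is expected to need the heating period.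

**Step 5**
Reactants: 8 (4R)-bicyclic vinylogous ester
Product: 9 C1 carbinol of 8 (1-hydroxy-1-isopropyl; both C1 epimers)
Conditions: i-PrMgCl, CeCl3, THF, −78 °C; aq. NaHCO3 work-up; crude used
Reagents that add atoms: isopropylmagnesium chloride, CC(C)[Mg]Cl
Why: The organocerium reagent is nucleophilic but weakly basic and should add 1,2 to the ring carbonyl faster than to the conjugated ester and without enolisation or β-hydride reduction; both C1 epimers are carried on because this centre becomes sp2 again in step 7.

**Step 6**
Reactants: 9 C1 carbinol of 8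
Product: 10 allylic diol (CH2OH on C7)
Conditions: i-Bu2AlH (4 equiv), CH2Cl2, −78 → −20 °C; aq. potassium sodium tartrate
Reagents that add atoms: none
Why: 1,2-Reduction of the conjugated ester to the primary allylic alcohol; the tertiary alkoxide and the enol ether survive the non-acidic conditions and work-up.

**Step 7**
Reactants: 10 allylic diol
Product: 13 (4R)-1-isopropyl-4,7-dimethyl dienone (C1=C10; C6=C7; 9-oxo), via allylic mesylate 11 (not isolated), via C7-methyl carbinol 12 (not isolated)
Conditions: MsCl, Et3N, THF, −40 °C; LiBHEt3 (5 equiv), −40 → 0 °C; then 1 M HCl, 0 °C, short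
Reagents that add atoms: methanesulfonyl chloride, CS(=O)(=O)Cl (kept only in 11); water, O (carbonyl oxygen of 13)
Why: The primary allylic alcohol is mesylated selectively and LiBHEt3 displaces the mesylate by SN2 to give the C7 methyl; the acid quench then ionises the tertiary allylic alcohol with help from the enol ether and hydrolyses the oxocarbenium ion at C9 (Stork–Danheiser transposition) to the C9 ketone with a new C1=C10 alkene, brief cold acid being meant to leave C6=C7 in place.

**Step 8**
Reactants: 13 (4R)-dienone
Product: 14 (4R,9R)-allylic alcohol (9β-OH)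
Conditions: (S)-2-methyl-CBS-oxazaborolidine (0.5 equiv), catecholborane, PhMe, −78 °C
Reagents that add atoms: none
Why: Corey–Bakshi–Shibata reduction with the fully substituted alkenyl arm (C10) as the large group should give the 9R carbinol by reagent control, whatever the weak bias of remote C4; any enantiomer left from step 4 becomes a separable diastereomer here.

**Step 9**
Reactants: 14 (4R,9R)-allylic alcohol
Product: 15 1β,10β-epoxy-9β-alcohol
Conditions: VO(acac)2 (5 mol %), t-BuOOH (1.2 equiv), CH2Cl2, 0 °C
Reagents that add atoms: tert-butyl hydroperoxide, CC(C)(C)OO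
Why: Hydroxyl-directed epoxidation: the vanadium alkoxide delivers oxygen to the allylic, tetrasubstituted C1=C10 alkene on the face of the C9 hydroxyl (allylic 1,3-strain holds C9–H beside the isopropyl group and the oxygen on the β face), which sets C1–O β and isopropyl α; the homoallylic C6=C7 reacts much more slowly.

**Step 10**
Reactants: 15 1β,10β-epoxy-9β-alcohol
Product: 16 1β,10β-epoxy-9-ketone
Conditions: Dess–Martin periodinane, NaHCO3, CH2Cl2, 0 °C → rt
Reagents that add atoms: none
Why: Buffered Dess–Martin oxidation gives the α,β-epoxy ketone without acid that could open the tetrasubstituted epoxide; the temporary C9 centre is no longer needed.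

**Step 11**
Reactants: 16 1β,10β-epoxy-9-ketone
Product: 17 trans-fused ketol (1β-OH; 1α-isopropyl; 10α-H; 9-oxo)
Conditions: SmI2 (2.5 equiv), THF/MeOH, −90 °C; pH 7 buffer
Reagents that add atoms: none
Why: Two-electron reductive opening of the α,β-epoxy ketone breaks the C10–O bond and leaves C1–O untouched (retention at C1); the samarium enolate is expected to be protonated at C10 on the α face, anti to the metal-bound C1 alkoxide that covers the β face together with the C4 methyl, and low temperature with an in situ proton source should prevent retro-aldol cleavage and dehydration.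

**Step 12**
Reactants: 17 trans-fused ketol
Product: 18 anti-1β,9α-diol
Conditions: Me4NBH(OAc)3, MeCN/AcOH, −30 °C
Reagents that add atoms: none
Why: Evans–Saksena reduction: the C1 hydroxyl binds boron and hydride is delivered intramolecularly to the β face of the C9 ketone, giving the anti 1,3-diol with the 9α (9S) carbinol.

**Step 13**
Reactants: 18 anti-1β,9α-diol
Product: 19 6α,7α-epoxy-1β,9α-diol
Conditions: VO(acac)2 (5 mol %), t-BuOOH, CH2Cl2, 0 °C → rt
Reagents that add atoms: tert-butyl hydroperoxide, CC(C)(C)OO
Why: Homoallylic hydroxyl-directed epoxidation from the C9 vanadate puts oxygen on the α face of C6=C7, which is also the face not screened by the C4 methyl.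

**Step 14**
Reactants: 19 6α,7α-epoxy-1β,9α-diol
Product: 20 9α-benzyl ether of 19
Conditions: NaH (1.1 equiv), BnBr, Bu4NI (cat.), THF/DMF, 0 °C → rt
Reagents that add atoms: benzyl bromide, BrCc1ccccc1
Why: Williamson etherification of the more acidic, less hindered secondary alkoxide while the tertiary carbinol stays free; a benzyl ether cannot migrate to the C1 alkoxide in step 17 and leaves under neutral conditions.

**Step 15**
Reactants: 21 vanillic acid
Product: 23 4-(benzyloxy)-3-methoxybenzoic acid, via benzyl ester 22 (not isolated)
Conditions: BnBr (2.2 equiv), K2CO3, DMF, 60 °C; then NaOH, MeOH/H2O, 60 °C; HCl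
Reagents that add atoms: benzyl bromide, BrCc1ccccc1; sodium hydroxide, [Na+].[OH-] (one carboxyl oxygen)
Why: O-Alkylation of phenoxide and carboxylate, then saponification of the benzyl ester in the same flask; the aryl benzyl ether is stable to hydroxide.

**Step 16**
Reactants: 23 4-(benzyloxy)-3-methoxybenzoic acid
Product: 24 4-(benzyloxy)-3-methoxybenzoyl chloride
Conditions: (COCl)2, DMF (cat.), CH2Cl2, 0 °C → rt
Reagents that add atoms: oxalyl chloride, O=C(Cl)C(Cl)=O
Why: Chlorination through the Vilsmeier chloroiminium salt gives the acid chloride under conditions that leave the benzyl ether intact.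

**Step 17**
Reactants: 20 9α-benzyl ether; 24 4-(benzyloxy)-3-methoxybenzoyl chloride
Product: 25 bis-benzyl-protected target (C1 aroate; 9α-OBn; aryl OBn)
Conditions: n-BuLi (1.05 equiv), THF, −78 °C; then 24, DMAP (cat.), −78 → 0 °C
Reagents that add atoms: none
Why: O-Acylation of the lithium alkoxide with an aroyl chloride is the standard esterification of hindered tertiary alcohols; no other acidic or migrating group is present and the trisubstituted epoxide should not be attacked at low temperature.

**Step 18**
Reactants: 25 bis-benzyl-protected target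
Product: 26 target
Conditions: H2 (1 atm), Pd(OH)2/C, EtOAc, rt
Reagents that add atoms: none
Why: Neutral hydrogenolysis removes both benzyl ethers without the base that could move the aroyl group from the tertiary to the secondary oxygen; the non-benzylic epoxide and the ester are expected to survive.

**Compound list**

1 | 3-methylcyclopent-2-en-1-one | CC1=CC(=O)CC1 | starting material
2 | 2-iodo-3-methylcyclopent-2-en-1-one | CC1=C(I)C(=O)CC1 | intermediate
3 | tributyl(1-ethoxyethenyl)stannane | CCCC[Sn](CCCC)(CCCC)C(=C)OCC | starting material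
4 | 2-(1-ethoxyethenyl)-3-methylcyclopent-2-en-1-one | C=C(OCC)C1=C(C)CCC1=O | intermediate
5 | methyl but-3-enoate | C=CCC(=O)OC | starting material
6 | methyl 2-diazobut-3-enoate | C=CC(=[N+]=[N-])C(=O)OC | intermediate
7 | methyl (1S,2R)-2-ethoxy-1-ethenyl-2-(2-methyl-5-oxocyclopent-1-en-1-yl)cyclopropane-1-carboxylate (ethenyl and cyclopentenyl cis) | C=C[C@@]1(C(=O)OC)C[C@@]1(OCC)C2=C(C)CCC2=O | intermediate (not isolated)
8 | (4R)-methyl 9-ethoxy-4-methyl-1-oxo bicyclic diene carboxylate (route numbering: C9=C10 enol ether, C6=C7, CO2Me on C7) | O=C1CC[C@]2(C)CC=C(C(=O)OC)CC(OCC)=C21 | intermediate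
9 | (4R)-1-hydroxy-1-isopropyl derivative of 8, both C1 epimers | CC(C)C1(O)CC[C@]2(C)CC=C(C(=O)OC)CC(OCC)=C12 | intermediate
10 | as 9 with CH2OH on C7 | CC(C)C1(O)CC[C@]2(C)CC=C(CO)CC(OCC)=C12 | intermediate
11 | as 10 with CH2OSO2CH3 on C7 | CC(C)C1(O)CC[C@]2(C)CC=C(COS(C)(=O)=O)CC(OCC)=C12 | intermediate (not isolated)
12 | as 10 with CH3 on C7 | CC(C)C1(O)CC[C@]2(C)CC=C(C)CC(OCC)=C12 | intermediate (not isolated)
13 | (4R)-1-isopropyl-4,7-dimethyl dienone (C1=C10, C6=C7, 9-oxo) | CC(C)C1=C2C(=O)CC(C)=CC[C@@]2(C)CC1 | intermediate
14 | (4R,9R)-allylic alcohol (9β-OH) from 13 | CC(C)C1=C2[C@H](O)CC(C)=CC[C@@]2(C)CC1 | intermediate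
15 | 1β,10β-epoxy-9β-ol (C6=C7 retained) | CC(C)[C@]12CC[C@]3(C)CC=C(C)C[C@@H](O)[C@]13O2 | intermediate
16 | 1β,10β-epoxy-9-one | CC(C)[C@]12CC[C@]3(C)CC=C(C)CC(=O)[C@]13O2 | intermediate
17 | (1R,4R,10R)-1-hydroxy-1-isopropyl-4,7-dimethyl-9-oxo ketol, trans-fused (10α-H), C6=C7 | O[C@@]1(C(C)C)CC[C@]2(C)CC=C(C)CC(=O)[C@H]21 | intermediate
18 | (1R,4R,9S,10S)-1β,9α-diol, C6=C7 | O[C@@]1(C(C)C)CC[C@]2(C)CC=C(C)C[C@H](O)[C@H]21 | intermediate
19 | (1R,4R,6S,7R,9S,10S)-6α,7α-epoxy-1β,9α-diol | O[C@@]1(C(C)C)CC[C@]2(C)C[C@@H]3O[C@]3(C)C[C@H](O)[C@H]21 | intermediate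
20 | 9α-O-benzyl ether of 19 | O[C@@]1(C(C)C)CC[C@]2(C)C[C@@H]3O[C@]3(C)C[C@H](OCc4ccccc4)[C@H]21 | intermediate
21 | vanillic acid | COc1cc(C(=O)O)ccc1O | starting material
22 | benzyl 4-(benzyloxy)-3-methoxybenzoate | COc1cc(C(=O)OCc2ccccc2)ccc1OCc1ccccc1 | intermediate (not isolated)
23 | 4-(benzyloxy)-3-methoxybenzoic acid | COc1cc(C(=O)O)ccc1OCc1ccccc1 | intermediate
24 | 4-(benzyloxy)-3-methoxybenzoyl chloride | COc1cc(C(Cl)=O)ccc1OCc1ccccc1 | intermediate
25 | C1 4-(benzyloxy)-3-methoxybenzoate of 20 | COc1cc(C(=O)O[C@@]2(C(C)C)CC[C@]3(C)C[C@@H]4O[C@]4(C)C[C@H](OCc5ccccc5)[C@H]32)ccc1OCc1ccccc1 | intermediate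
26 | (1R,4R,6S,7R,9S,10S)-6α,7α-epoxy-9α-hydroxy-1-isopropyl-4,7-dimethyl bicycle, C1 4-hydroxy-3-methoxybenzoate | COc1cc(C(=O)O[C@@]2(C(C)C)CC[C@]3(C)C[C@@H]4O[C@]4(C)C[C@H](O)[C@H]32)ccc1O | target

**Totals and risks**

Total steps: 18. Longest linear sequence: 15 steps from 1 (steps 1, 2, 4 to 14, 17, 18).

Step 4. What may go wrong: loss of enantio- or cis-diastereocontrol when the carbenoid is transferred to a 1,1-disubstituted enol ether, or a Cope shift (inward C4 methyl) too slow at the temperatures where the chiral catalyst is selective, so that the donor–acceptor cyclopropane opens instead. Fallback, from 4 and 6 back to 14: the cycloaddition is run with achiral Rh2(O2CC7H15)4 in refluxing hexane, where carbenoid transfer and Cope shift run together. This gives 8 together with its mirror image ent-8 F2 (through 7 and ent-7 F1). Steps 5 to 7 carry the racemate on (mirror images ent-9 F3, ent-10 F4, ent-11 F5, ent-12 F6, ent-13 F7). The CBS reduction of step 8 then acts as the resolving step: reagent control should give the 9R carbinol from both antipodes, that is 14 and its (4S,9R) diastereomer 4-epi-14 F8, which are separated by chromatography.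

Step 11. What may go wrong: proton delivery to C10 on the β face by methanol bound to samarium, which would give the cis-fused ketol. Base cannot correct this, because C8 is the more acidic α-position and C6=C7 would move into conjugation. Retro-aldol opening of ring A is a second loss channel. Fallback, from 16 back to 17: the epoxy ketone is opened without a proton donor (SmI2, THF, −78 °C) and the enolate–alkoxide is silylated in the flask (Me3SiCl, Et3N) to the bis(trimethylsilyl) derivative F9 (C9 silyl enol ether, C1 silyl ether). The isolated silyl enol ether is then protonated under reagent control with the SnCl4 complex of enantiopure BINOL (Lewis-acid-assisted chiral Brønsted acid, a known enantioselective protonation of silyl enol ethers of 2-substituted cycloalkanones), the BINOL antipode being chosen for the α face. This gives the C1-silylated ketol F10, and citric acid in methanol returns 17.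

Step 17. What may go wrong: O-acylation of the shielded tertiary alkoxide is too slow, so the acid chloride is consumed elsewhere and 20 is recovered. Fallback, from 20 back to 25: the ester carbonyl is attached first as a small electrophile and the aryl group last. The potassium alkoxide of 20 (KH, THF) reacts with 1,1′-carbonyldiimidazole to give the imidazole-1-carboxylate F11. [4-(Benzyloxy)-3-methoxyphenyl]magnesium bromide F12 (from commercial 1-(benzyloxy)-4-bromo-2-methoxybenzene and Mg) then displaces imidazole at −40 °C (ester formation from a Grignard reagent and an alkoxycarbonylimidazole) to give 25.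

**Further compounds**

F1 | step 4 | ent-7, methyl (1R,2S)-2-ethoxy-1-ethenyl-2-(2-methyl-5-oxocyclopent-1-en-1-yl)cyclopropane-1-carboxylate | C=C[C@]1(C(=O)OC)C[C@]1(OCC)C2=C(C)CCC2=O
F2 | step 4 | ent-8, (4S)-bicyclic vinylogous ester | O=C1CC[C@@]2(C)CC=C(C(=O)OC)CC(OCC)=C21
F3 | step 4 | ent-9, (4S) C1 carbinol, both C1 epimers | CC(C)C1(O)CC[C@@]2(C)CC=C(C(=O)OC)CC(OCC)=C12
F4 | step 4 | ent-10, (4S) allylic diol | CC(C)C1(O)CC[C@@]2(C)CC=C(CO)CC(OCC)=C12
F5 | step 4 | ent-11, (4S) allylic mesylate | CC(C)C1(O)CC[C@@]2(C)CC=C(COS(C)(=O)=O)CC(OCC)=C12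
F6 | step 4 | ent-12, (4S) C7-methyl carbinol | CC(C)C1(O)CC[C@@]2(C)CC=C(C)CC(OCC)=C12
F7 | step 4 | ent-13, (4S)-dienone | CC(C)C1=C2C(=O)CC(C)=CC[C@]2(C)CC1
F8 | step 4 | 4-epi-14, (4S,9R)-allylic alcohol | CC(C)C1=C2[C@H](O)CC(C)=CC[C@]2(C)CC1
F9 | step 11 | 1β-trimethylsilyloxy C9 trimethylsilyl enol ether (C9=C10) | C[Si](C)(C)O[C@@]1(C(C)C)CC[C@]2(C)CC=C(C)CC(O[Si](C)(C)C)=C21
F10 | step 11 | C1 trimethylsilyl ether of 17 | C[Si](C)(C)O[C@@]1(C(C)C)CC[C@]2(C)CC=C(C)CC(=O)[C@H]21
F11 | step 17 | C1 imidazole-1-carboxylate of 20 | O=C(O[C@@]1(C(C)C)CC[C@]2(C)C[C@@H]3O[C@]3(C)C[C@H](OCc4ccccc4)[C@H]21)n5ccnc5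
F12 | step 17 | [4-(benzyloxy)-3-methoxyphenyl]magnesium bromide | COc1cc([Mg]Br)ccc1OCc1ccccc1
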